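## The problem

The target (32) is 6-hydroxy-8-(2-hydroxy-4-methoxy-6-pentylphenoxy)-3-pentyl-1H-isochromen-1-one. It is an isocoumarin (benzo ring A fused to a pyranone) joined through an ether oxygen at C8 to a second benzene ring (ring B). It has no stereocenter, so every difficulty is one of regiochemistry and functional-group differentiation. The ether oxygen sits on ring A next to the carbon that carries the lactone carbonyl, and on ring B between a hydroxyl (C2') and a pentyl chain (C6'). A phenol with two ortho substituents of this kind couples poorly in Ullmann or SNAr reactions. The four phenolic oxygens occur in three states: free at C6 and C2', methylated at C4', bridging at C8/C1'. They must be told apart without a late selective alkylation. Ring B is olivetol with an extra oxygen between one hydroxyl and the pentyl chain, so it is electron-rich and sensitive to oxidants and to electrophiles such as formaldehyde. The enol lactone opens with alkoxide and exchanges oxygen for nitrogen with ammonia, so it is best closed last and under acid. The enabling feature is on ring A: C6–OH and C8–OAr are meta, C8a carries C1 and C4a carries C4. This is the pattern produced when a vinylketene (C8a, C4a, C5 and the carbonyl carbon C6) combines with an ynol ether (C7 and C8, with the ether oxygen already attached).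

## Retrosynthesis

Target 32 is cut at O2–C1, with C1 taken back to a nitrile, giving keto nitrile 29. The forward reaction is an acid-mediated closure of the ketone enol onto the nitrile and hydrolysis of the imidate; the same acid removes both methoxymethyl groups. A benzoate precursor would be the usual choice, but the nitrile is what the ring-forming step delivers, and a hindered 2,6-disubstituted nitrile cannot easily be hydrolysed first.

Keto nitrile 29 is cut at C4–C3, between the benzylic carbon and the ketone carbonyl. This gives tolunitrile 24 and Weinreb amide 27, the latter made from hexanoyl chloride 23 and N,O-dimethylhydroxylamine hydrochloride 26. The nitrile acidifies the ortho methyl group, so lateral lithiation gives anion 28 and the amide stops at the ketone stage. Cutting C3–pentyl instead would require a more elaborate benzylic electrophile.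

Bis-acetal 24 comes from phenol 23 by protection of the one free hydroxyl. Using the same acetal as on ring B lets both leave in the final step.

Phenol 23 is cut at C6–C7, C8–C8a and C5–C6 (isocoumarin numbering), which dissolves ring A into diazo keto nitrile 18 and aryl ethynyl ether 12. The neighbouring cut, at the diaryl ether C8–O, would require coupling the doubly ortho-substituted phenol 7 to an ortho-substituted aryl halide. Here instead the oxygen is already bonded to an sp carbon and ring A is built around it. The precursors are an acyclic five-carbon diazo compound and a single aromatic ring. The forward reaction must deliver one regioisomer, with aryloxy next to the nitrile-bearing carbon.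

Ynol ether 12 is cut at the C(sp)–O bond through dichlorovinyl ether 10 to phenol 7 and trichloroethylene 8. Addition of a phenoxide to dichloroacetylene 9, formed in the flask, followed by elimination and halogen–lithium exchange to acetylide 11, is the standard entry to ynol ethers and tolerates ortho substitution.

Phenol 7 is traced through formate 6 to aldehyde 5 (C–C to C–O by Baeyer–Villiger oxidation), then to 4, 3 and olivetol 1. The formyl group has two roles: its hydrogen bond to the ortho hydroxyl lets the para hydroxyl of 3 be methylated alone, and its carbon is then exchanged for the oxygen that becomes the bridge. Direct oxidation of olivetol 1 would give no such differentiation.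

Diazo compound 18 is cut at the diazo group to β-keto nitrile 17, and 17 at the acyl–CH2 bond to methacryloyl chloride 14 and cyanoacetic acid 13, used as dianion 15 with loss of CO2 from acid 16.

## Roads not taken

Alternative 1: The cut removes the two isolated C–O bonds, C6–O on ring A and C4'–O on ring B, leaving methyl 2-[2-(methoxymethoxy)-6-pentylphenoxy]-6-methylbenzoate A2.
- Forward step: [Ir(OMe)(cod)]2 (a monovalent iridium precatalyst) with 4,4'-di-tert-butyl-2,2'-bipyridine and B2pin2 would borylate the one C–H on each ring that has no ortho neighbour. Oxidation with KHSO5 would then give methyl 4-hydroxy-2-[4-hydroxy-2-(methoxymethoxy)-6-pentylphenoxy]-6-methylbenzoate A1.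
- Merits: the steric rule predicts both sites, two C–O bonds form in one operation, and no photochemistry, diazo compound or sensitive alkyne is needed. It is probably shorter and operationally simpler than the chosen plan up to A1.
- Weak points: A1 has two free phenols that must end up different. The ring B hydroxyl must be methylated while the more acidic ring A hydroxyl, para to the ester, stays free, which runs against the intrinsic bias and costs a protection detour. A2 itself still needs the hindered diaryl ether coupling.
- Comparison: the chosen plan fixes all three oxygen states on one ring before the rings are joined, and forms the ether without a coupling.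

Alternative 2: Ring B is cut at C1'–C6' and C3'–C4'.
- Forward step: under KOt-Bu, N,N-diethyl-4-(methoxymethoxy)-2-methyl-6-(2-oxopropoxy)benzamide A4 would add through its aryloxy-bearing carbon to methyl (E)-oct-2-enoate A5, and Claisen closure would give the racemic trans dione A3. Aromatization and methylation would follow.
- Merits: the reagents are cheap and the chemistry is ionic and scalable. Like the chosen plan, it brings the ether oxygen in on a non-aromatic carbon, here by simple O-alkylation, and it avoids light and a labile ynol ether.
- Weak points: A3 carries the aryloxy group on a ring that is one elimination away from aromatic. Loss of the ring A phenoxide from an enol tautomer gives olivetol 1 with no oxidant at all, so the dehydrogenation must outrun a redox-neutral collapse. The two new ring B hydroxyls then still need differentiating, and the amide must be converted into the lactone.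
- Comparison: in the chosen plan ring B is aromatic and differentiated from 7 onward, and the final event of the ring construction is a tautomerization that cannot expel the aryloxy group.

Alternative 3: The pyranone is cut at C4a–C4 and O2–C3.
- Forward step: [Cp*RhCl2]2 (a trivalent rhodium complex) would activate the only ortho C–H of 4-(benzyloxy)-2-[2-(benzyloxy)-4-methoxy-6-pentylphenoxy]benzoic acid A7 and couple it with the sulfoxonium ylide 1-[dimethyl(oxo)-λ6-sulfanylidene]heptan-2-one A8. Cyclodehydration would give the dibenzyl ether A6 of the target.
- Merits: the pyranone forms in one catalytic step with regiochemistry that cannot err. This is a better endgame than the three operations (steps 10, 12, 13) of the chosen plan.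
- Weak points: A7 must first be assembled by the hindered ether coupling. The carboxylate sits beside a bulky aryloxy group, which may hinder cyclometalation. Debenzylation of A6 by hydrogenolysis puts the C3–C4 double bond at risk, and Lewis acids put the C4' methyl ether at risk.
- Comparison: the chosen plan makes ring A and the ether bond together, and its protecting groups leave in the step that closes the lactone.

Key step: step 9

Assumption: the terminal ynol ether 12, shielded by two ortho substituents, is taken to survive rapid chromatography and use within hours, as 2,6-disubstituted aryloxyacetylenes generally do.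

## Route

Step 1
Reactants: 1 olivetol (5-pentylbenzene-1,3-diol)
Product: 3 2,4-dihydroxy-6-pentylbenzaldehyde, via aryl iminium chloride 2 (not isolated)
Conditions: POCl3, DMF, 0 °C to rt; then H2O, 50 °C
Reagents that add atoms: N,N-dimethylformamide, CN(C)C=O; water, O
Why: Vilsmeier–Haack formylation of a resorcinol goes para to one hydroxyl and ortho to the other, as with orcinol; the iminium 2 is hydrolysed on aqueous warming.

Step 2
Reactants: 3 2,4-dihydroxy-6-pentylbenzaldehyde
Product: 4 2-hydroxy-4-methoxy-6-pentylbenzaldehyde
Conditions: MeI (1.05 equiv), K2CO3, acetone, rt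
Reagents that add atoms: iodomethane, CI
Why: Williamson methylation; the C2 hydroxyl is held in a hydrogen bond to the aldehyde, so the more acidic and freer C4 hydroxyl should react alone with one equivalent.

Step 3
Reactants: 4 2-hydroxy-4-methoxy-6-pentylbenzaldehyde
Product: 5 4-methoxy-2-(methoxymethoxy)-6-pentylbenzaldehyde
Conditions: MOMCl, i-Pr2NEt, CH2Cl2, 0 °C to rt
Reagents that add atoms: chloromethyl methyl ether, COCCl
Why: Standard acetal protection of a phenol; the group withstands peracid, organolithiums and light and is removed by the acid of the last step.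

Step 4
Reactants: 5 4-methoxy-2-(methoxymethoxy)-6-pentylbenzaldehyde
Product: 7 4-methoxy-2-(methoxymethoxy)-6-pentylphenol, via aryl formate 6 (not isolated)
Conditions: mCPBA, CH2Cl2, 0 °C to rt; then K2CO3 (cat.), MeOH, rt
Reagents that add atoms: 3-chloroperoxybenzoic acid, OOC(=O)c1cccc(Cl)c1
Why: Baeyer–Villiger oxidation of an ortho/para-alkoxy benzaldehyde proceeds with aryl migration to the formate, which methanolysis cleaves to the phenol.

Step 5
Reactants: 7 4-methoxy-2-(methoxymethoxy)-6-pentylphenol; 8 trichloroethylene
Product: 10 2-{[(E)-1,2-dichloroethenyl]oxy}-5-methoxy-1-(methoxymethoxy)-3-pentylbenzene, via dichloroacetylene 9 (not isolated)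
Conditions: K2CO3, DMF, 70 °C, under Ar
Reagents that add atoms: none
Why: Base turns 8 into dichloroacetylene 9, to which the phenoxide adds in anti fashion to give the E-dichlorovinyl ether; this is the known phenol–trichloroethylene reaction, and the small electrophile tolerates the two ortho groups.

Step 6
Reactants: 10 2-{[(E)-1,2-dichloroethenyl]oxy}-5-methoxy-1-(methoxymethoxy)-3-pentylbenzene
Product: 12 2-(ethynyloxy)-5-methoxy-1-(methoxymethoxy)-3-pentylbenzene, via lithium aryloxyacetylide 11 (not isolated)
Conditions: n-BuLi (2.2 equiv), THF, −78 °C; then MeOH, −78 °C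
Reagents that add atoms: none
Why: Elimination of HCl to the chloroalkynyl ether and chlorine–lithium exchange give acetylide 11, protonated cold; this is the established dichlorovinyl ether route to ynol ethers. At −78 °C ring metalation next to the acetal should not compete.

Step 7
Reactants: 13 cyanoacetic acid; 14 methacryloyl chloride
Product: 17 4-methyl-3-oxopent-4-enenitrile, via dilithio cyanoacetate 15 (not isolated), via 2-cyano-4-methyl-3-oxopent-4-enoic acid 16 (not isolated)
Conditions: n-BuLi (2 equiv per 13), THF, −78 °C; 14 (0.5 equiv), −78 to −40 °C; then 1 M HCl, rt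
Reagents that add atoms: none
Why: C-acylation of the cyanoacetate dianion by an acid chloride followed by decarboxylation on acidification is a standard β-keto nitrile synthesis. The second equivalent of dianion keeps the product as its enolate, shielding the enone until the quench; 17 is used at once.

Step 8
Reactants: 17 4-methyl-3-oxopent-4-enenitrile
Product: 18 2-diazo-4-methyl-3-oxopent-4-enenitrile
Conditions: 4-acetamidobenzenesulfonyl azide, Et3N, MeCN, 0 °C
Reagents that add atoms: 4-acetamidobenzenesulfonyl azide, CC(=O)Nc1ccc(cc1)S(=O)(=O)N=[N+]=[N-]
Why: Regitz diazo transfer to an active methylene flanked by ketone and nitrile is fast under mild amine base, and should outpace self-Michael addition of 17.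

Step 9
Reactants: 18 2-diazo-4-methyl-3-oxopent-4-enenitrile; 12 2-(ethynyloxy)-5-methoxy-1-(methoxymethoxy)-3-pentylbenzene
Product: 23 4-hydroxy-2-[4-methoxy-2-(methoxymethoxy)-6-pentylphenoxy]-6-methylbenzonitrile, via cyano(isopropenyl)ketene 19 (not isolated), via 4-vinylcyclobutenone 20 (not isolated), via dienylketene 21 (not isolated), via cyclohexadienone tautomer 22 (not isolated)
Conditions: 18 (1.5 equiv, added in portions), hν (350–365 nm, Pyrex), ClCH2CH2Cl, rt; then 80 °C
Reagents that add atoms: none
Why: Proposed new method: the closest known reaction type is the Danheiser benzannulation in its photochemical diazo ketone form, where a photo-Wolff rearrangement gives a vinylketene that combines with an alkoxy- or siloxyalkyne; new here are the cyano group on the diazo carbon and an aryl ynol ether, and the case rests on each elementary event being known on its own (photo-Wolff rearrangement of 2-diazo-3-oxo nitriles to cyanoketenes, (2+2) addition of cyanoketenes and of ordinary ketenes to ynol ethers, thermal opening of 4-vinylcyclobutenones). Irradiation of 18 expels N2 and the isopropenyl group, the only group that can migrate, shifts to the carbene carbon to give ketene 19. The unsubstituted, nucleophilic alkyne carbon of 12 attacks the ketene carbonyl carbon and the aryloxy-bearing carbon bonds to the cyano-bearing carbon, closing cyclobutenone 20 by (2+2) cycloaddition; its quaternary stereocenter is racemic and is destroyed in the next event. Warming opens 20 by four-electron conrotatory cleavage to dienylketene 21, whose ketene carbon closes onto the isopropenyl CH2 by six-electron disrotatory electrocyclization to form the six-membered carbocycle (ring A) as dienone 22, which tautomerizes to phenol 23. The bonds formed are C6–C7, C8–C8a and C5–C6 in isocoumarin numbering, and no stereocenter remains. The selectivity needed is regiochemical (aryloxy next to the nitrile-bearing carbon, meta to the new hydroxyl) and is secured by the polarization of the ynol ether matched to the strongly electrophilic central carbon of the cyanoketene, which should also offset the lower nucleophilicity of an aryl ynol ether. A linear nitrile cannot act as a heterodiene, so the (4+2) trapping open to acyl- or ester-substituted ketenes is excluded; only the isomer of 21 with isopropenyl cis to the ketene arm can cyclize, the other returning to 20 through the reversible ring opening.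

Step 10
Reactants: 23 4-hydroxy-2-[4-methoxy-2-(methoxymethoxy)-6-pentylphenoxy]-6-methylbenzonitrile
Product: 24 2-[4-methoxy-2-(methoxymethoxy)-6-pentylphenoxy]-4-(methoxymethoxy)-6-methylbenzonitrile
Conditions: MOMCl, i-Pr2NEt, CH2Cl2, 0 °C to rt
Reagents that add atoms: chloromethyl methyl ether, COCCl
Why: Acetal protection of an acidic para-cyanophenol; it removes the acidic proton before the lateral metalation and matches the ring B protecting group.

Step 11
Reactants: 25 hexanoyl chloride; 26 N,O-dimethylhydroxylamine hydrochloride
Product: 27 N-methoxy-N-methylhexanamide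
Conditions: K2CO3, H2O/CH2Cl2, 0 °C to rt
Reagents that add atoms: none
Why: Schotten–Baumann acylation gives the Weinreb amide.

Step 12
Reactants: 24 2-[4-methoxy-2-(methoxymethoxy)-6-pentylphenoxy]-4-(methoxymethoxy)-6-methylbenzonitrile; 27 N-methoxy-N-methylhexanamide
Product: 29 2-[4-methoxy-2-(methoxymethoxy)-6-pentylphenoxy]-4-(methoxymethoxy)-6-(2-oxoheptyl)benzonitrile, via benzylic lithium species 28 (not isolated)
Conditions: LiN(i-Pr)2 (1.1 equiv), THF, −78 °C; then 27, −78 to −40 °C; AcOH, −78 °C
Reagents that add atoms: none
Why: Lateral lithiation of an ortho-tolunitrile followed by acylation with a Weinreb amide; the chelated tetrahedral adduct prevents over-addition and does not quench anion 28 by proton transfer. Any adduct that closes onto the nitrile would still converge on 32 in step 13.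

Step 13
Reactants: 29 2-[4-methoxy-2-(methoxymethoxy)-6-pentylphenoxy]-4-(methoxymethoxy)-6-(2-oxoheptyl)benzonitrile
Product: 32 6-hydroxy-8-(2-hydroxy-4-methoxy-6-pentylphenoxy)-3-pentyl-1H-isochromen-1-one, via diphenol keto nitrile 30 (not isolated), via 1-iminoisochromene 31 (not isolated)
Conditions: conc. aq HCl, MeOH, 65 °C
Reagents that add atoms: water, O
Why: Pinner-type addition of the ketone enol oxygen to the protonated nitrile (6-exo-dig) gives cyclic imidate 31, whose C=NH is hydrolysed to the lactone carbonyl. The same acid methanolyses both acetals, the formaldehyde unit leaving as dimethoxymethane and not as a free electrophile towards ring B.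

## Compound list

1 | olivetol (5-pentylbenzene-1,3-diol) | CCCCCc1cc(O)cc(O)c1 | starting material
2 | N-[(2,4-dihydroxy-6-pentylphenyl)methylidene]-N-methylmethanaminium chloride | CCCCCc1cc(O)cc(O)c1C=[N+](C)C.[Cl-] | intermediate (not isolated)
3 | 2,4-dihydroxy-6-pentylbenzaldehyde | CCCCCc1cc(O)cc(O)c1C=O | intermediate
4 | 2-hydroxy-4-methoxy-6-pentylbenzaldehyde | CCCCCc1cc(OC)cc(O)c1C=O | intermediate
5 | 4-methoxy-2-(methoxymethoxy)-6-pentylbenzaldehyde | CCCCCc1cc(OC)cc(OCOC)c1C=O | intermediate
6 | 4-methoxy-2-(methoxymethoxy)-6-pentylphenyl formate | CCCCCc1cc(OC)cc(OCOC)c1OC=O | intermediate (not isolated)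
7 | 4-methoxy-2-(methoxymethoxy)-6-pentylphenol | CCCCCc1cc(OC)cc(OCOC)c1O | intermediate
8 | trichloroethylene | ClC=C(Cl)Cl | starting material
9 | dichloroacetylene | ClC#CCl | intermediate (not isolated)
10 | 2-{[(E)-1,2-dichloroethenyl]oxy}-5-methoxy-1-(methoxymethoxy)-3-pentylbenzene | Cl/C=C(/Cl)Oc1c(OCOC)cc(OC)cc1CCCCC | intermediate
11 | lithium [4-methoxy-2-(methoxymethoxy)-6-pentylphenoxy]ethynide | [Li]C#COc1c(OCOC)cc(OC)cc1CCCCC | intermediate (not isolated)
12 | 2-(ethynyloxy)-5-methoxy-1-(methoxymethoxy)-3-pentylbenzene | C#COc1c(OCOC)cc(OC)cc1CCCCC | intermediate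
13 | cyanoacetic acid | N#CCC(=O)O | starting material
14 | methacryloyl chloride | CC(=C)C(=O)Cl | starting material
15 | dilithio cyanoacetate (lithium 2-cyano-2-lithioacetate) | [Li]C(C#N)C(=O)O[Li] | intermediate (not isolated)
16 | 2-cyano-4-methyl-3-oxopent-4-enoic acid | CC(=C)C(=O)C(C#N)C(=O)O | intermediate (not isolated)
17 | 4-methyl-3-oxopent-4-enenitrile | CC(=C)C(=O)CC#N | intermediate
18 | 2-diazo-4-methyl-3-oxopent-4-enenitrile | CC(=C)C(=O)C(=[N+]=[N-])C#N | intermediate
19 | 3-methyl-2-(oxomethylidene)but-3-enenitrile (cyano(isopropenyl)ketene) | CC(=C)C(C#N)=C=O | intermediate (not isolated)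
20 | racemic 2-[4-methoxy-2-(methoxymethoxy)-6-pentylphenoxy]-4-oxo-1-(prop-1-en-2-yl)cyclobut-2-ene-1-carbonitrile | CC(=C)C1(C#N)C(=O)C=C1Oc1c(OCOC)cc(OC)cc1CCCCC | intermediate (not isolated)
21 | (2Z)-3-[4-methoxy-2-(methoxymethoxy)-6-pentylphenoxy]-5-oxo-2-(prop-1-en-2-yl)penta-2,4-dienenitrile | O=C=C/C(Oc1c(OCOC)cc(OC)cc1CCCCC)=C(C#N)\C(C)=C | intermediate (not isolated)
22 | 6-[4-methoxy-2-(methoxymethoxy)-6-pentylphenoxy]-2-methyl-4-oxocyclohexa-1,5-diene-1-carbonitrile | N#CC1=C(C)CC(=O)C=C1Oc1c(OCOC)cc(OC)cc1CCCCC | intermediate (not isolated)
23 | 4-hydroxy-2-[4-methoxy-2-(methoxymethoxy)-6-pentylphenoxy]-6-methylbenzonitrile | N#Cc1c(C)cc(O)cc1Oc1c(OCOC)cc(OC)cc1CCCCC | intermediate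
24 | 2-[4-methoxy-2-(methoxymethoxy)-6-pentylphenoxy]-4-(methoxymethoxy)-6-methylbenzonitrile | N#Cc1c(C)cc(OCOC)cc1Oc1c(OCOC)cc(OC)cc1CCCCC | intermediate
25 | hexanoyl chloride | CCCCCC(=O)Cl | starting material
26 | N,O-dimethylhydroxylamine hydrochloride | CNOC.Cl | starting material
27 | N-methoxy-N-methylhexanamide | CCCCCC(=O)N(C)OC | intermediate
28 | {2-cyano-3-[4-methoxy-2-(methoxymethoxy)-6-pentylphenoxy]-5-(methoxymethoxy)phenyl}methyllithium | [Li]Cc1cc(OCOC)cc(Oc2c(OCOC)cc(OC)cc2CCCCC)c1C#N | intermediate (not isolated)
29 | 2-[4-methoxy-2-(methoxymethoxy)-6-pentylphenoxy]-4-(methoxymethoxy)-6-(2-oxoheptyl)benzonitrile | CCCCCC(=O)Cc1cc(OCOC)cc(Oc2c(OCOC)cc(OC)cc2CCCCC)c1C#N | intermediate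
30 | 4-hydroxy-2-(2-hydroxy-4-methoxy-6-pentylphenoxy)-6-(2-oxoheptyl)benzonitrile | CCCCCC(=O)Cc1cc(O)cc(Oc2c(O)cc(OC)cc2CCCCC)c1C#N | intermediate (not isolated)
31 | 8-(2-hydroxy-4-methoxy-6-pentylphenoxy)-1-imino-3-pentyl-1H-isochromen-6-ol | CCCCCC1=Cc2cc(O)cc(Oc3c(O)cc(OC)cc3CCCCC)c2C(=N)O1 | intermediate (not isolated)
32 | 6-hydroxy-8-(2-hydroxy-4-methoxy-6-pentylphenoxy)-3-pentyl-1H-isochromen-1-one | CCCCCc1cc2cc(O)cc(Oc3c(O)cc(OC)cc3CCCCC)c2c(=O)o1 | target

## Step count and risks

Total steps: 13. Longest linear sequence: 10 (steps 1–6, 9, 10, 12, 13).

Step 9 (key step, proposed new method).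
- What may go wrong: slow capture of ketene 19 by the weakly nucleophilic aryl ynol ether, so that the ketene dimerizes or acylates the product phenol. Closure of a zwitterionic adduct through the isopropenyl terminus instead of the cyano-bearing carbon would place hydroxyl ortho to the nitrile. The aryl ether chromophore may photodegrade.
- Fallback (known chemistry, gives up the benzannulation): it sets out from phenol 7. SNAr with commercial 4-bromo-2-fluoro-6-methylbenzonitrile (N#Cc1c(C)cc(Br)cc1F; Cs2CO3, DMSO, 100 °C) displaces the fluoride ortho to the nitrile and should give 4-bromo-2-[4-methoxy-2-(methoxymethoxy)-6-pentylphenoxy]-6-methylbenzonitrile F1. Palladium-catalysed hydroxylation of the aryl bromide (Pd2(dba)3, a zerovalent palladium source, with t-BuXPhos and KOH in dioxane/H2O at 100 °C) should then give phenol 23, where the route resumes. The nitrile, flanked by two ortho groups, should resist hydration.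

Step 6.
- What may go wrong: oligomerization or hydration of the terminal ynol ether during concentration and chromatography; to a lesser degree, ring metalation next to the acetal by excess n-BuLi.
- Fallback: it sets out from acetylide 11. Trapping with Me3SiCl in place of MeOH gives the robust {[4-methoxy-2-(methoxymethoxy)-6-pentylphenoxy]ethynyl}trimethylsilane F2, which can be purified and stored. Compound 12 is released with n-Bu4NF in THF at 0 °C immediately before step 9, and its filtered solution is used directly.

Step 7.
- What may go wrong: conjugate addition of dianion 15 to the methacryloyl unit, and oligomerization of 17 (an enone carrying its own active methylene) during the warm acidic decarboxylation.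
- Fallback: it sets out from methacryloyl chloride 14. Reaction with 26 and K2CO3 gives N-methoxy-N,2-dimethylprop-2-enamide F3. LiCH2CN (from MeCN and n-BuLi, THF, −78 °C) adds to the amide carbonyl, and the chelated adduct keeps ketone and active methylene masked until a cold AcOH quench. This returns 17, which is taken straight into step 8.

Step 12.
- What may go wrong: slow acyl transfer from the Weinreb amide to the stabilized anion 28, leaving time for the anion to add to the nitrile of a second molecule.
- Fallback: it sets out from 24. The same anion is quenched at −78 °C with hexanal, a much faster electrophile, to give racemic 2-(2-hydroxyheptyl)-6-[4-methoxy-2-(methoxymethoxy)-6-pentylphenoxy]-4-(methoxymethoxy)benzonitrile F4. Dess–Martin oxidation of F4 returns ketone 29.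

Step 13.
- What may go wrong: hydration of the nitrile to the primary amide and closure through nitrogen to an isoquinolone, stalling at the hindered nitrile, or electrophilic attack of acetal-derived formaldehyde equivalents on ring B.
- Fallback: it sets out from 24 and exchanges the nitrile for an ester before the side chain is built.
  - i-Bu2AlH (toluene, −78 °C, then aqueous acid) gives 2-[4-methoxy-2-(methoxymethoxy)-6-pentylphenoxy]-4-(methoxymethoxy)-6-methylbenzaldehyde F5.
  - NaClO2/NaH2PO4 with 2-methylbut-2-ene gives the corresponding benzoic acid F6.
  - MeI/K2CO3 gives methyl ester F7.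
  - Lateral lithiation with LiN(i-Pr)2 and acylation with 27 gives methyl 2-[4-methoxy-2-(methoxymethoxy)-6-pentylphenoxy]-4-(methoxymethoxy)-6-(2-oxoheptyl)benzoate F8.
  - HCl in MeOH then effects enol lactonization and acetal removal, rejoining the route at target 32.

## Further compounds

F1 | step 9 | 4-bromo-2-[4-methoxy-2-(methoxymethoxy)-6-pentylphenoxy]-6-methylbenzonitrile | N#Cc1c(C)cc(Br)cc1Oc1c(OCOC)cc(OC)cc1CCCCC
F2 | step 6 | {[4-methoxy-2-(methoxymethoxy)-6-pentylphenoxy]ethynyl}trimethylsilane | C[Si](C)(C)C#COc1c(OCOC)cc(OC)cc1CCCCC
F3 | step 7 | N-methoxy-N,2-dimethylprop-2-enamide | CC(=C)C(=O)N(C)OC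
F4 | step 12 | racemic 2-(2-hydroxyheptyl)-6-[4-methoxy-2-(methoxymethoxy)-6-pentylphenoxy]-4-(methoxymethoxy)benzonitrile | CCCCCC(O)Cc1cc(OCOC)cc(Oc2c(OCOC)cc(OC)cc2CCCCC)c1C#N
F5 | step 13 | 2-[4-methoxy-2-(methoxymethoxy)-6-pentylphenoxy]-4-(methoxymethoxy)-6-methylbenzaldehyde | O=Cc1c(C)cc(OCOC)cc1Oc1c(OCOC)cc(OC)cc1CCCCC
F6 | step 13 | 2-[4-methoxy-2-(methoxymethoxy)-6-pentylphenoxy]-4-(methoxymethoxy)-6-methylbenzoic acid | OC(=O)c1c(C)cc(OCOC)cc1Oc1c(OCOC)cc(OC)cc1CCCCC
F7 | step 13 | methyl 2-[4-methoxy-2-(methoxymethoxy)-6-pentylphenoxy]-4-(methoxymethoxy)-6-methylbenzoate | COC(=O)c1c(C)cc(OCOC)cc1Oc1c(OCOC)cc(OC)cc1CCCCC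
F8 | step 13 | methyl 2-[4-methoxy-2-(methoxymethoxy)-6-pentylphenoxy]-4-(methoxymethoxy)-6-(2-oxoheptyl)benzoate | CCCCCC(=O)Cc1cc(OCOC)cc(Oc2c(OCOC)cc(OC)cc2CCCCC)c1C(=O)OC
A1 | alternative 1 | methyl 4-hydroxy-2-[4-hydroxy-2-(methoxymethoxy)-6-pentylphenoxy]-6-methylbenzoate | COC(=O)c1c(C)cc(O)cc1Oc1c(OCOC)cc(O)cc1CCCCC
A2 | alternative 1 | methyl 2-[2-(methoxymethoxy)-6-pentylphenoxy]-6-methylbenzoate | COC(=O)c1c(C)cccc1Oc1c(OCOC)cccc1CCCCC
A3 | alternative 2 | racemic trans N,N-diethyl-2-[(2,4-dioxo-6-pentylcyclohexyl)oxy]-4-(methoxymethoxy)-6-methylbenzamide (one enantiomer drawn) | CCCCC[C@@H]1CC(=O)CC(=O)[C@H]1Oc1cc(OCOC)cc(C)c1C(=O)N(CC)CC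
A4 | alternative 2 | N,N-diethyl-4-(methoxymethoxy)-2-methyl-6-(2-oxopropoxy)benzamide | CC(=O)COc1cc(OCOC)cc(C)c1C(=O)N(CC)CC
A5 | alternative 2 | methyl (E)-oct-2-enoate | CCCCC/C=C/C(=O)OC
A6 | alternative 3 | 6-(benzyloxy)-8-[2-(benzyloxy)-4-methoxy-6-pentylphenoxy]-3-pentyl-1H-isochromen-1-one | CCCCCc1cc2cc(OCc3ccccc3)cc(Oc3c(OCc4ccccc4)cc(OC)cc3CCCCC)c2c(=O)o1
A7 | alternative 3 | 4-(benzyloxy)-2-[2-(benzyloxy)-4-methoxy-6-pentylphenoxy]benzoic acid | OC(=O)c1ccc(OCc2ccccc2)cc1Oc1c(OCc2ccccc2)cc(OC)cc1CCCCC
A8 | alternative 3 | 1-[dimethyl(oxo)-λ6-sulfanylidene]heptan-2-one | CCCCCC(=O)C=S(C)(C)=O
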